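**Retrosynthetic overview**
The side chain is counted from C1' (benzylic) to C17' (methyl). The target is 5-[(8'Z,11'Z,16'S)-16'-hydroxyheptadeca-8',11'-dienyl]benzene-1,3-diol, and the last step is a single acid deprotection of two MOM ethers and one TBS ether.
Key disconnection C7'–C8': a primary alkyllithium (arene plus C1'–C7') and an (E)-alkenyl pinacol boronate (C8'–C17') are joined on boron in a Zweifel olefination. The iodine-triggered 1,2-shift forms the bond, and the anti elimination expels boron while turning the E alkene into the Z alkene.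
Enabling feature: C8'=C9' is a cis-1,2-disubstituted alkene with one H on each carbon. C7' is an unbranched primary CH2 that migrates cleanly, the doubly allylic C10'H2 is spared any metal hydride or warm base, and the benzene ring lies seven CH2 groups away as a spectator.
Fragments: C10'–C11' comes from copper-catalysed coupling of a terminal alkyne with a commercial C3 chloroallyl boronate, C11'=C12' from semihydrogenation, and C14'–C15' from opening (S)-propylene oxide, which supplies C16'. The aryl–C1' bond comes from a B-alkyl Suzuki–Miyaura coupling.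
Rings: no ring is formed, since the benzene ring is bought as 5-bromoresorcinol. The only temporary ring is the dioxaborolane, which leaves in the key step.

Key step: step 9

**Route**

Step 1
Reactants: 1 4-bromo-1-(trimethylsilyl)but-1-yne; 2 (S)-propylene oxide
Product: 4 (2S)-7-(trimethylsilyl)hept-6-yn-2-ol, via Grignard reagent 3 (not isolated)
Conditions: Mg, THF, 40 °C; then CuI (10 mol %), 2, THF, −30 to 0 °C; aq NH4Cl
Reagents that add atoms: none
Why: Copper-catalysed Grignard opening of a terminal epoxide should proceed by SN2 attack at the unsubstituted CH2, so the C–O bond at the stereocentre is never touched and the S configuration of 2 becomes C16' of the target.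

Step 2
Reactants: 4 (2S)-7-(trimethylsilyl)hept-6-yn-2-ol
Product: 5 (2S)-2-(tert-butyldimethylsilyloxy)-7-(trimethylsilyl)hept-6-yne
Conditions: TBSCl, imidazole, CH2Cl2, rt
Reagents that add atoms: TBSCl, CC(C)(C)[Si](C)(C)Cl
Why: Imidazole-promoted silyl ether formation masks the only acidic proton of this fragment ahead of the organolithium step and does not touch the stereocentre.

Step 3
Reactants: 5 (2S)-2-(tert-butyldimethylsilyloxy)-7-(trimethylsilyl)hept-6-yne
Product: 6 (2S)-2-(tert-butyldimethylsilyloxy)hept-6-yne
Conditions: K2CO3 (0.2 equiv), MeOH, rt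
Reagents that add atoms: none
Why: Carbonate-catalysed methanolysis of the alkynyl–silicon bond (protiodesilylation) is fast, whereas the secondary TBS ether should be stable under these conditions.

Step 4
Reactants: 6 (2S)-2-(tert-butyldimethylsilyloxy)hept-6-yne; 7 (E)-2-(3-chloroprop-1-en-1-yl)-4,4,5,5-tetramethyl-1,3,2-dioxaborolane
Product: 9 2-[(1E,9S)-9-(tert-butyldimethylsilyloxy)dec-1-en-4-yn-1-yl]-4,4,5,5-tetramethyl-1,3,2-dioxaborolane, via allylic iodide 8 (not isolated)
Conditions: NaI (1.1 equiv), CuI (20 mol %), K2CO3 (2 equiv), DMF, rt, argon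
Reagents that add atoms: none
Why: Finkelstein exchange followed by copper-catalysed allylic substitution by a terminal alkyne (1,4-enyne synthesis) should occur at the primary allylic carbon with the E alkene retained, because an SN2' course would have to strike the hindered boron-bearing carbon and break the C=C–B conjugation, and carbonate in dry DMF is too weak an activator to move the alkenyl group from boron to copper.

Step 5
Reactants: 9 2-[(1E,9S)-9-(tert-butyldimethylsilyloxy)dec-1-en-4-yn-1-yl]-4,4,5,5-tetramethyl-1,3,2-dioxaborolane
Product: 10 2-[(1E,4Z,9S)-9-(tert-butyldimethylsilyloxy)deca-1,4-dien-1-yl]-4,4,5,5-tetramethyl-1,3,2-dioxaborolane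
Conditions: H2 (1 atm), Pd/CaCO3 poisoned with Pb(OAc)2 (Lindlar catalyst), quinoline, EtOAc, rt, stopped after one equivalent of H2
Reagents that add atoms: none
Why: Lindlar semihydrogenation delivers both hydrogens to one face of the adsorbed alkyne and should therefore set the Z geometry of C11'=C12', the alkyne being bound far more strongly than the product alkene or the hindered, electron-poor alkenyl boronate.

Step 6
Reactants: 11 5-bromobenzene-1,3-diol
Product: 12 1-bromo-3,5-bis(methoxymethoxy)benzene
Conditions: MOMCl (2.5 equiv), i-Pr2NEt (3 equiv), CH2Cl2, 0 °C to rt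
Reagents that add atoms: MOMCl, COCCl
Why: Williamson-type O-alkylation of both phenols gives acetal ethers that withstand base, palladium catalysis, organolithiums and methoxide and that leave under mild acid compatible with Z alkenes.

Step 7
Reactants: 12 1-bromo-3,5-bis(methoxymethoxy)benzene; 13 hept-6-en-1-ol
Product: 15 7-[3,5-bis(methoxymethoxy)phenyl]heptan-1-ol, via bis-boryl adduct 14 (not isolated)
Conditions: 9-BBN (2.2 equiv), THF, 0 °C to rt; then 12, Pd(dppf)Cl2 (5 mol %), 3 M aq NaOH, THF, 65 °C
Reagents that add atoms: none
Why: Anti-Markovnikov hydroboration of the terminal alkene (the free OH merely takes up a second equivalent of 9-BBN as a borinate that the aqueous base hydrolyses) followed by B-alkyl Suzuki–Miyaura coupling forms the aryl–C1' bond, and the aryl bromide, whose alkoxy groups stand meta to bromine, should add to zerovalent palladium about as readily as bromobenzene.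

Step 8
Reactants: 15 7-[3,5-bis(methoxymethoxy)phenyl]heptan-1-ol
Product: 16 1-(7-iodoheptyl)-3,5-bis(methoxymethoxy)benzene
Conditions: I2, PPh3, imidazole, CH2Cl2, 0 °C to rt
Reagents that add atoms: iodine, II
Why: Appel-type iodination converts the primary alcohol by SN2 displacement of the oxyphosphonium ion, and imidazole keeps the medium non-acidic so that the MOM acetals should survive.

Step 9
Reactants: 16 1-(7-iodoheptyl)-3,5-bis(methoxymethoxy)benzene; 10 2-[(1E,4Z,9S)-9-(tert-butyldimethylsilyloxy)deca-1,4-dien-1-yl]-4,4,5,5-tetramethyl-1,3,2-dioxaborolane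
Product: 20 tert-butyl({(2S,6Z,9Z)-17-[3,5-bis(methoxymethoxy)phenyl]heptadeca-6,9-dien-2-yl}oxy)dimethylsilane, via alkyllithium 17 (not isolated), via lithium borate 18 (not isolated), via iodoboronate 19 (not isolated)
Conditions: t-BuLi (2.0 equiv), Et2O–pentane, −78 °C; 10, THF, −78 °C; I2 (1.2 equiv), THF, −78 °C; NaOMe (3 equiv), MeOH, −78 °C to rt
Reagents that add atoms: none
Why: Lithium–iodine exchange on 16 gives alkyllithium 17, which adds to the empty orbital on boron in 10 to give borate 18; iodine then attacks the now electron-rich C8'=C9' bond, the C7' methylene migrates from boron to C8' antiperiplanar to the breaking C8'–I bond of the iodonium ion to give 19, and methoxide binds to boron and triggers anti elimination of boron and iodide. This is the Zweifel olefination in its boronic ester form (alkenyl pinacol boronate plus organolithium, then I2 and NaOMe), a known route to Z-1,2-disubstituted alkenes. No ring is closed and no new stereocentre remains: the two transient centres C8' and C9' of 19 are fixed relative to each other by the anti migration whichever alkene face iodine attacks, and the anti elimination turns that relation into the Z geometry, so the easily made E boronate is inverted while C16' and the C11'=C12' Z alkene are bystanders. The step needs iodine to choose C8'=C9', which the negative charge on boron secures over the neutral C11'=C12' alkene and the MOM-protected benzene ring at −78 °C, and it needs a single migrating group, which the pinacol ligand secures because C7' is the only carbon substituent on boron besides the alkenyl group. Lithium–iodine exchange with exactly two equivalents of t-BuLi and the addition to boron should both outrun deprotonation of the ring carbon between the two MOM ethers and of the doubly allylic C10'H2. In one flask the step forms C7'–C8', completes the C17 chain and the skipped Z,Z-diene and removes the boron activating group without any transition metal, hydride or warm base that could move the 1,4-diene into conjugation, and surplus 17 is returned to 16 by the iodine.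

Step 10
Reactants: 20 tert-butyl({(2S,6Z,9Z)-17-[3,5-bis(methoxymethoxy)phenyl]heptadeca-6,9-dien-2-yl}oxy)dimethylsilane
Product: 21 Hansfordiol D, 5-[(8Z,11Z,16S)-16-hydroxyheptadeca-8,11-dien-1-yl]benzene-1,3-diol
Conditions: HCl (1 M) in MeOH–THF, 40 °C
Reagents that add atoms: none
Why: Acid-catalysed acetal exchange of the MOM groups and solvolysis of the silyl ether in methanol should free all three hydroxy groups in one operation, methanol trapping the formaldehyde unit as its dimethyl acetal, while the isolated Z alkenes, the doubly allylic CH2 and the C16' carbinol centre (no C–O cleavage) are not affected by dilute acid at this temperature.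

**Compound list**
1 | 4-bromo-1-(trimethylsilyl)but-1-yne | C[Si](C)(C)C#CCCBr | starting material
2 | (S)-propylene oxide, (2S)-2-methyloxirane | C[C@H]1CO1 | starting material
3 | [4-(trimethylsilyl)but-3-yn-1-yl]magnesium bromide (not isolated) | C[Si](C)(C)C#CCC[Mg]Br | intermediate
4 | (2S)-7-(trimethylsilyl)hept-6-yn-2-ol | C[C@H](O)CCCC#C[Si](C)(C)C | intermediate
5 | (2S)-2-(tert-butyldimethylsilyloxy)-7-(trimethylsilyl)hept-6-yne | C[C@H](O[Si](C)(C)C(C)(C)C)CCCC#C[Si](C)(C)C | intermediate
6 | (2S)-2-(tert-butyldimethylsilyloxy)hept-6-yne | C[C@H](O[Si](C)(C)C(C)(C)C)CCCC#C | intermediate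
7 | (E)-2-(3-chloroprop-1-en-1-yl)-4,4,5,5-tetramethyl-1,3,2-dioxaborolane | ClC/C=C/B1OC(C)(C)C(C)(C)O1 | starting material
8 | (E)-2-(3-iodoprop-1-en-1-yl)-4,4,5,5-tetramethyl-1,3,2-dioxaborolane (not isolated) | IC/C=C/B1OC(C)(C)C(C)(C)O1 | intermediate
9 | 2-[(1E,9S)-9-(tert-butyldimethylsilyloxy)dec-1-en-4-yn-1-yl]-4,4,5,5-tetramethyl-1,3,2-dioxaborolane | C[C@H](O[Si](C)(C)C(C)(C)C)CCCC#CC/C=C/B1OC(C)(C)C(C)(C)O1 | intermediate
10 | 2-[(1E,4Z,9S)-9-(tert-butyldimethylsilyloxy)deca-1,4-dien-1-yl]-4,4,5,5-tetramethyl-1,3,2-dioxaborolane | C[C@H](O[Si](C)(C)C(C)(C)C)CCC/C=C\C/C=C/B1OC(C)(C)C(C)(C)O1 | intermediate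
11 | 5-bromobenzene-1,3-diol (5-bromoresorcinol) | Oc1cc(O)cc(Br)c1 | starting material
12 | 1-bromo-3,5-bis(methoxymethoxy)benzene | COCOc1cc(Br)cc(OCOC)c1 | intermediate
13 | hept-6-en-1-ol | C=CCCCCCO | starting material
14 | 9-{7-[(9-borabicyclo[3.3.1]nonan-9-yl)oxy]heptyl}-9-borabicyclo[3.3.1]nonane (not isolated) | B1(CCCCCCCOB2C3CCCC2CCC3)C2CCCC1CCC2 | intermediate
15 | 7-[3,5-bis(methoxymethoxy)phenyl]heptan-1-ol | OCCCCCCCc1cc(OCOC)cc(OCOC)c1 | intermediate
16 | 1-(7-iodoheptyl)-3,5-bis(methoxymethoxy)benzene | ICCCCCCCc1cc(OCOC)cc(OCOC)c1 | intermediate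
17 | {7-[3,5-bis(methoxymethoxy)phenyl]heptyl}lithium (not isolated) | [Li]CCCCCCCc1cc(OCOC)cc(OCOC)c1 | intermediate
18 | lithium pinacolato borate carrying the (1E,4Z,9S)-9-(tert-butyldimethylsilyloxy)deca-1,4-dienyl group and the 7-arylheptyl group on boron (not isolated) | [Li+].C[C@H](O[Si](C)(C)C(C)(C)C)CCC/C=C\C/C=C/[B-]1(CCCCCCCc2cc(OCOC)cc(OCOC)c2)OC(C)(C)C(C)(C)O1 | intermediate
19 | 2-{(2S,6Z,9S,10S)-17-[3,5-bis(methoxymethoxy)phenyl]-2-(tert-butyldimethylsilyloxy)-9-iodoheptadec-6-en-10-yl}-4,4,5,5-tetramethyl-1,3,2-dioxaborolane (not isolated; the 9R,10R isomer with the same relative configuration forms beside it and gives the same alkene) | C[C@H](O[Si](C)(C)C(C)(C)C)CCC/C=C\C[C@H](I)[C@@H](B1OC(C)(C)C(C)(C)O1)CCCCCCCc1cc(OCOC)cc(OCOC)c1 | intermediate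
20 | tert-butyl({(2S,6Z,9Z)-17-[3,5-bis(methoxymethoxy)phenyl]heptadeca-6,9-dien-2-yl}oxy)dimethylsilane | C[C@H](O[Si](C)(C)C(C)(C)C)CCC/C=C\C/C=C\CCCCCCCc1cc(OCOC)cc(OCOC)c1 | intermediate
21 | Hansfordiol D, 5-[(8Z,11Z,16S)-16-hydroxyheptadeca-8,11-dien-1-yl]benzene-1,3-diol | C[C@H](O)CCC/C=C\C/C=C\CCCCCCCc1cc(O)cc(O)c1 | target

**Step count and risks**
Total step count: 10. Longest linear sequence: 7 steps (steps 1 to 5, then 9 and 10).

Step 4. What may go wrong:
- Attack at the boron-bearing end of the allyl system (SN2' course).
- Transfer of the alkenyl group from boron to copper, followed by protodeboronation.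
- Base-induced migration of the skipped enyne into conjugation.

The fallback installs boron only after the C10'–C11' bond exists. It sets out from 6 and comes back at 9. Compound 6 is coupled with commercial 3-bromo-1-(trimethylsilyl)prop-1-yne (CuI, NaI, K2CO3, DMF, rt) to give the silyl-capped skipped diyne F1. Buffered fluoride (TBAF, AcOH, THF, 0 °C) removes only the alkynyl silyl group and gives the terminal skipped diyne F2. Hydroboration with pinacolborane catalysed by Cp2Zr(H)Cl (CH2Cl2, rt) then adds syn and anti-Markovnikov to the terminal alkyne, which reacts faster than the internal one, and gives 9.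

Step 9. What may go wrong:
- Proton transfer to the alkyllithium from the ring position between the two MOM ethers, or from C10'H2, before the borate has formed.
- Incomplete borate formation.
- Partial syn elimination that erodes the Z geometry.

The fallback replaces the boron-templated union with a stereoretentive Negishi coupling that needs no strong base. It sets out from 9 and 16 and comes back at 20.
- Bromine (CH2Cl2, −78 °C) adds anti to the alkenyl boronate of 9, the alkyne being much less reactive, to give the vicinal dibromide F3.
- NaOMe in MeOH induces anti elimination of boron and bromide to give the (Z)-bromoenyne F4.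
- Direct zinc insertion into 16 (Zn dust, LiCl, THF, 40 °C) gives the alkylzinc iodide F5.
- Coupling of F5 with F4 under Pd(dppf)Cl2 catalysis (THF, rt) with retention of geometry gives the (Z)-enyne F6.
- Semihydrogenation of F6 under the conditions of step 5 gives 20.

Step 5. What may go wrong:
- Over-reduction.
- Hydrogenation of the alkenyl boronate.
- Palladium-hydride-induced Z to E isomerisation, or double-bond migration in the 1,4-diene.

The fallback replaces catalytic hydrogenation with hydroboration and protodeboronation. It sets out from 9 and comes back at 10. Dicyclohexylborane (1 equiv, THF, 0 °C) adds syn to the internal alkyne to give the alkenyl(dicyclohexyl)borane F7. The regioisomer with boron on the neighbouring alkyne carbon converges on the same product. Acetic acid (rt) cleaves only the dialkylboryl–carbon bond with retention, leaves the pinacol boronate intact and gives 10.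

**Further compounds**
F1 | step 4 | (9S)-9-(tert-butyldimethylsilyloxy)-1-(trimethylsilyl)deca-1,4-diyne | C[C@H](O[Si](C)(C)C(C)(C)C)CCCC#CCC#C[Si](C)(C)C
F2 | step 4 | (2S)-2-(tert-butyldimethylsilyloxy)deca-6,9-diyne | C[C@H](O[Si](C)(C)C(C)(C)C)CCCC#CCC#C
F3 | step 9 | 2-[(1R,2S,9S)-1,2-dibromo-9-(tert-butyldimethylsilyloxy)dec-4-yn-1-yl]-4,4,5,5-tetramethyl-1,3,2-dioxaborolane (the 1S,2R isomer forms beside it and gives the same bromoalkene) | C[C@H](O[Si](C)(C)C(C)(C)C)CCCC#CC[C@H](Br)[C@@H](B1OC(C)(C)C(C)(C)O1)Br
F4 | step 9 | (2S,9Z)-10-bromo-2-(tert-butyldimethylsilyloxy)dec-9-en-6-yne | C[C@H](O[Si](C)(C)C(C)(C)C)CCCC#CC/C=C\Br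
F5 | step 9 | {7-[3,5-bis(methoxymethoxy)phenyl]heptyl}zinc iodide | I[Zn]CCCCCCCc1cc(OCOC)cc(OCOC)c1
F6 | step 9 | tert-butyl({(2S,9Z)-17-[3,5-bis(methoxymethoxy)phenyl]heptadec-9-en-6-yn-2-yl}oxy)dimethylsilane | C[C@H](O[Si](C)(C)C(C)(C)C)CCCC#CC/C=C\CCCCCCCc1cc(OCOC)cc(OCOC)c1
F7 | step 5 | 2-[(1E,4Z,9S)-9-(tert-butyldimethylsilyloxy)-5-(dicyclohexylboranyl)deca-1,4-dien-1-yl]-4,4,5,5-tetramethyl-1,3,2-dioxaborolane | C[C@H](O[Si](C)(C)C(C)(C)C)CCC/C(B(C1CCCCC1)C1CCCCC1)=C\C/C=C/B1OC(C)(C)C(C)(C)O1
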